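## Structural features

- The target is a (2S)-flavanone. Ring C (O1, C2, C3, C4, C4a, C8a) is a 2,3-dihydro-4H-chromen-4-one fused to the phloroglucinol-type ring A (C4a to C8a), and C2 carries ring B, a 4-hydroxy-3,5-dimethoxyphenyl group.
- Ring A is fully differentiated: C5–OH (hydrogen-bonded to C4=O), C6–geranyl, C7–OH and C8–H. The (2E)-3,7-dimethylocta-2,6-dienyl chain therefore sits between two phenolic oxygens and para to O1.
- C2 is the only stereocentre and has no stereogenic neighbour, so nothing in the substrate can relay its configuration and absolute control must come from a catalyst. It is benzylic, oxygen-bearing and β to the C4 ketone, so opening of the O1–C2 bond (retro-oxa-Michael to the 2′-hydroxychalcone) erases it.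
- Fragile groups: the two trisubstituted alkenes (protic or Lewis acids can cyclise them onto the C5/C7 oxygens, and any allyl-transposition mechanism loses the 2E geometry), the electron-rich phenols, and the O1–C2 bond.
- The real difficulty is twofold. The geranyl group must sit at C6 and not C8, a choice that in the usual chemistry depends on which of two ortho oxygens closes ring C. And C2 must be set without passing through the chalcone manifold, where both regiochemistry and configuration equilibrate.
- The key step exploits the fact that O1–C2–C3–C4=O is the saturated form of a vinylogous ester. Removing the C2–C1′ bond leaves a flat, achiral 4H-chromen-4-one whose C2=C3 bond accepts ring B as a nucleophile, so ring C never has to be closed or opened at the stereocentre.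
- The supporting steps exploit the local twofold symmetry of ring A about the C6···C8a axis: before C4 is attached, the C5 and C7 oxygens are equivalent and the two carbons ortho to the C8a oxygen are homotopic.

## Logic of the disconnections

**20 ⇒ 19.** The three aryl O–CH2OMe bonds (at O5, O7 and O4′) are cut. The phenols must be masked through the organometallic steps, and on ring A the same acetal also serves as the metalation director. The gain is one protecting-group type and a single final operation. The forward step must hydrolyse three acetals without touching the 1,5-diene or opening O1–C2.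

**19 ⇒ 13 + 18 (key).** The C2–C1′ bond is cut. This removes the stereocentre and all of ring B in one convergent operation and leaves the achiral chromone 13, in which regiochemistry is already locked. The forward step must select one face of C2 under catalyst control, add 1,4 and only once, and ignore the geranyl alkenes.

**13 ⇒ 10 ⇒ 9 (through 11 and 12).** The O1–C2 bond (conjugate addition–elimination by the phenol) and the C3–C4 bond (acetylide addition to the aldehyde) are cut, so C2 and C3 come from acetylene. Only one phenol is free in 9, so ring C can close in only one direction. The forward steps need an oxidation that spares the phenol and a 6-endo rather than 5-exo closure.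

**9 ⇒ 7.** The C4–C4a bond (formyl carbon to ring A) is cut. In 7 the two positions ortho to the free hydroxyl are homotopic and the para position is blocked, so formylation at either gives 9 and no other isomer. This is the step that answers the C6-versus-C8 question. It demands an ortho-specific, non-acidic formylation.

**7 ⇒ 6 ⇒ 3 + 4 (through 5).** The O–Si bond and the aryl–CH2 bond (C6–C1″) are cut. The carbon between the two acetal oxygens of 3 is the natural metalation site, and 4 brings the whole C10 chain with its 2E geometry already in place. The forward step needs metalation between the acetals (not next to the silyl ether) and substitution at the primary carbon of 4 without allylic transposition.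

**3 ⇒ 2 ⇒ 1.** Two O–CH2OMe bonds and one O–Si bond are cut. The three equivalent hydroxyls of 1 are divided two-plus-one, which is the only desymmetrisation the route needs. The demand is acceptable mono-silylation, met by using 1 in excess.

**18 ⇒ 15 ⇒ 14 (through 16 and 17).** The C–B bond and one O–CH2OMe bond are cut, leading back to a commercial bromophenol. The forward step needs halogen–lithium exchange and a work-up mild enough to keep the acetal.

## Other disconnections considered

Alternative 1: Cut O1–C2 (the route most chemists would draw first). The C-geranylated acetophenone A1 would be condensed with the ring-B aldehyde to chalcone A2, and ring C closed by 6-endo oxa-Michael addition. In A2 two ortho hydroxyls compete, so 6- and 8-geranyl flavanones both form. Protecting one of them normally leaves the more hindered hydroxyl next to the chain free, which leads to the 8-isomer. The ring closure is also reversible, so C2 is under thermodynamic control, and catalytic asymmetric versions work best only with an extra activating group on the enone. The chosen plan never makes or breaks O1–C2 at the stage where C2 is stereogenic.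

Alternative 2: Cut C6–C1″ by an aromatic para-Claisen–Cope cascade. Heating the O-geranyl ether A3 would give the ortho-dienone A4 by a first [3,3] shift and then move the chain to the para carbon by a second [3,3] shift, unmasking the phenol to give 9. The first shift turns the chain into a tertiary 3,7-dimethylocta-1,6-dien-3-yl group and destroys the 2E alkene. The Cope step rebuilds that alkene through a chair in which methyl and homoprenyl differ little in size, so 9 would be accompanied by its 2Z isomer A5, which is very hard to separate. The cascade is short but gives up a stereochemical element that the commercial bromide 4 supplies for free, and it does nothing for C2.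

Alternative 3: Cut C4–C4a. The (S)-β-aryloxy acid A6 would be made by Mitsunobu inversion of the (R)-β-hydroxy ester A7 with the symmetric phenol 7, and ring C closed by intramolecular acylation. Either ortho position of the aryloxy ring gives the same product, so the symmetry argument of the chosen route also holds here. The stereocentre, however, would be set by an SN2 reaction at a benzylic carbon bearing a para-oxygenated arene, where ionisation and elimination to the cinnamate compete. The acylation also needs acid activation, which the acetals and the 1,5-diene tolerate poorly, and the β-aryloxy carbonyl can eliminate before it cyclises. The chosen plan sets C2 in a catalyst-controlled C–C bond formation on a substrate with no leaving group at C2.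

Key step: step 10

Assumption: the (S)-configured biaryl bisphosphine is taken to attack the same enone face of 13 as it does in 2-cyclohexenone, which corresponds to the C2 Re face and to 2S; if the sense of induction proves opposite, the (R)-ligand is used with no other change.

## Route

Step 1
Reactants: 1 phloroglucinol (benzene-1,3,5-triol)
Product: 2 5-{[tri(propan-2-yl)silyl]oxy}benzene-1,3-diol
Conditions: i-Pr3SiCl (1.0 equiv), 1 (3 equiv), imidazole (2 equiv), DMF, 0 °C → rt
Reagents that add atoms: chlorotri(propan-2-yl)silane, CC(C)[Si](Cl)(C(C)C)C(C)C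
Why: Silylation of one of three equivalent phenols; the excess of cheap, water-soluble 1 should suppress bis-silylation and is washed out on work-up. The bulky silyl ether marks the oxygen that will become O1 and later blocks metalation next to it.

Step 2
Reactants: 2 5-{[tri(propan-2-yl)silyl]oxy}benzene-1,3-diol
Product: 3 [3,5-bis(methoxymethoxy)phenoxy]tri(propan-2-yl)silane
Conditions: MOMCl (2.6 equiv), i-Pr2NEt (3 equiv), CH2Cl2, 0 °C → rt
Reagents that add atoms: chloromethyl methyl ether, COCCl
Why: Standard O-alkylation of phenols with an alkoxymethyl chloride under amine base, which the silyl ether tolerates. The two acetals are the later C5 and C7 oxygens and the directing groups for step 3.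

Step 3
Reactants: 3 [3,5-bis(methoxymethoxy)phenoxy]tri(propan-2-yl)silane; 4 geranyl bromide, (2E)-1-bromo-3,7-dimethylocta-2,6-diene
Product: 6 {4-[(2E)-3,7-dimethylocta-2,6-dien-1-yl]-3,5-bis(methoxymethoxy)phenoxy}tri(propan-2-yl)silane, via aryllithium 5 (not isolated)
Conditions: n-BuLi (1.15 equiv), THF, 0 °C → rt, 1 h; then CuI (copper monoiodide, 10 mol %), 4 (1.2 equiv), −78 °C → rt
Reagents that add atoms: none
Why: Directed ortho-metalation; the C–H flanked by both acetal oxygens is the cooperative, most acidic site, while the bulky, non-coordinating silyl ether shields the other two positions. Copper-mediated SN2 substitution at the primary carbon of 4 should be favoured because attack at the disubstituted γ-carbon would create a quaternary centre next to a 2,6-disubstituted arene, so the 2E alkene is carried over unchanged.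

Step 4
Reactants: 6 {4-[(2E)-3,7-dimethylocta-2,6-dien-1-yl]-3,5-bis(methoxymethoxy)phenoxy}tri(propan-2-yl)silane
Product: 7 4-[(2E)-3,7-dimethylocta-2,6-dien-1-yl]-3,5-bis(methoxymethoxy)phenol
Conditions: Bu4NF (1.1 equiv), THF, 0 °C; aq NH4Cl
Reagents that add atoms: none
Why: Fluoride cleavage of an aryl silyl ether; acetals and alkenes are inert. The phenol released is the only free hydroxyl and has two homotopic ortho positions.

Step 5
Reactants: 7 4-[(2E)-3,7-dimethylocta-2,6-dien-1-yl]-3,5-bis(methoxymethoxy)phenol
Product: 9 3-[(2E)-3,7-dimethylocta-2,6-dien-1-yl]-6-hydroxy-2,4-bis(methoxymethoxy)benzaldehyde, via salicyl alcohol 8 (not isolated)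
Conditions: MgCl2 (2 equiv), Et3N (4 equiv), (CH2O)n (6 equiv), MeCN, 80 °C; aq citric acid work-up
Reagents that add atoms: paraformaldehyde (source of formaldehyde), C=O
Why: Casnati–Skattebøl ortho-formylation: the magnesium phenoxide delivers formaldehyde to the ortho carbon through a chelate, and a second formaldehyde oxidises the benzylic alkoxide 8 by hydride transfer. Both ortho positions are homotopic and the para position is blocked, so only 9 can form, which fixes the chain between the two protected oxygens (the future C6). The medium is basic, so acetals and alkenes should survive.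

Step 6
Reactants: 9 3-[(2E)-3,7-dimethylocta-2,6-dien-1-yl]-6-hydroxy-2,4-bis(methoxymethoxy)benzaldehyde
Product: 10 rac-1-{3-[(2E)-3,7-dimethylocta-2,6-dien-1-yl]-6-hydroxy-2,4-bis(methoxymethoxy)phenyl}prop-2-yn-1-ol
Conditions: HC≡CMgBr (3 equiv), THF, −20 → 0 °C; aq NH4Cl; used crude
Reagents that add atoms: ethynylmagnesium bromide, C#C[Mg]Br
Why: Grignard 1,2-addition to the aldehyde; the first equivalent is consumed by the phenol. The carbinol centre is formed racemic and is removed in step 7, and the crude product is carried on at once because an ortho-hydroxybenzylic alcohol ionises easily.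

Step 7
Reactants: 10 rac-1-{3-[(2E)-3,7-dimethylocta-2,6-dien-1-yl]-6-hydroxy-2,4-bis(methoxymethoxy)phenyl}prop-2-yn-1-ol
Product: 13 6-[(2E)-3,7-dimethylocta-2,6-dien-1-yl]-5,7-bis(methoxymethoxy)-4H-chromen-4-one, via ynone 11 (not isolated), via enaminone 12 (not isolated)
Conditions: MnO2 (15 equiv), CH2Cl2, rt; filter; Et2NH (1.5 equiv), EtOH, rt; then AcOH (2 equiv), 40 °C
Reagents that add atoms: none
Why: MnO2 oxidises the activated benzylic–propargylic carbinol to ynone 11, and diethylamine adds in conjugate fashion to give the push–pull enaminone 12. The ortho phenol then closes ring C by 6-endo addition–elimination with loss of the amine (the standard ynone/enaminone chromone synthesis), and the amine route avoids the 5-exo mode. Only one phenol is free, so the ring can close only towards the 6-geranyl isomer.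

Step 8
Reactants: 14 4-bromo-2,6-dimethoxyphenol
Product: 15 5-bromo-1,3-dimethoxy-2-(methoxymethoxy)benzene
Conditions: MOMCl (1.5 equiv), i-Pr2NEt (2 equiv), CH2Cl2, 0 → 40 °C
Reagents that add atoms: chloromethyl methyl ether, COCCl
Why: O-Alkylation of a hindered but acidic phenol. The same acetal as on ring A is chosen so that one final step removes all three.

Step 9
Reactants: 15 5-bromo-1,3-dimethoxy-2-(methoxymethoxy)benzene
Product: 18 [3,5-dimethoxy-4-(methoxymethoxy)phenyl]boronic acid, via aryllithium 16 (not isolated), via lithium borate 17 (not isolated)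
Conditions: n-BuLi (1.1 equiv), THF, −78 °C; B(Oi-Pr)3 (1.5 equiv), −78 °C → rt; aq NH4Cl (pH ≈ 6)
Reagents that add atoms: triisopropyl borate, CC(C)OB(OC(C)C)OC(C)C; water, O
Why: Bromine–lithium exchange is faster than any ortho-metalation at −78 °C. The borate traps the aryllithium as ate complex 17, and near-neutral hydrolysis gives the boronic acid without cleaving the acetal.

Step 10
Reactants: 13 6-[(2E)-3,7-dimethylocta-2,6-dien-1-yl]-5,7-bis(methoxymethoxy)-4H-chromen-4-one; 18 [3,5-dimethoxy-4-(methoxymethoxy)phenyl]boronic acid
Product: 19 (2S)-2-[3,5-dimethoxy-4-(methoxymethoxy)phenyl]-6-[(2E)-3,7-dimethylocta-2,6-dien-1-yl]-5,7-bis(methoxymethoxy)-2,3-dihydro-4H-chromen-4-one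
Conditions: [RhCl(C2H4)2]2 (2 mol %), (S)-MeO-F12-BIPHEP [(S)-2,2′-bis{bis(3,4,5-trifluorophenyl)phosphino}-6,6′-dimethoxy-1,1′-biphenyl, 4.4 mol %], aq KOH (10 mol %), 18 (3 equiv), CH2Cl2–H2O 10:1, 30 °C
Reagents that add atoms: none
Why: Hayashi–Miyaura asymmetric 1,4-addition of an arylboronic acid, the reaction type that converts chromones into flavanones. Transmetalation of 18 to the hydroxo complex of monovalent rhodium gives an aryl–rhodium species; the C2=C3 bond of 13 coordinates, the aryl group migrates to C2, and the resulting rhodium oxa-π-allyl is protonated at C3 by water, regenerating Rh–OH. No ring is closed: ring C is already in place, so O1–C2 is neither made nor broken and neither a chalcone nor a 6/8 scramble can arise. The single new stereocentre C2 is set under catalyst control by the C2-symmetric (S)-bisphosphine, whose quadrant model delivers the aryl group to the C2 Re face and so gives 2S. The step needs 1,4- over 1,2-addition and one addition only; the electron-poor ligand (fast insertion into the enone), the non-coordinating solvent and the peri C5 acetal that shields the product ketone should secure this. It also needs chemoselectivity over the geranyl alkenes, which follows because aryl–rhodium inserts only into the coordinating, electron-poor C2=C3 bond. The near-neutral medium keeps 19 closed, so C2 should not be eroded by retro-oxa-Michael opening.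

Step 11
Reactants: 19 (2S)-2-[3,5-dimethoxy-4-(methoxymethoxy)phenyl]-6-[(2E)-3,7-dimethylocta-2,6-dien-1-yl]-5,7-bis(methoxymethoxy)-2,3-dihydro-4H-chromen-4-one
Product: 20 (2S)-5,7-dihydroxy-2-(4-hydroxy-3,5-dimethoxyphenyl)-6-[(2E)-3,7-dimethylocta-2,6-dien-1-yl]-2,3-dihydro-4H-chromen-4-one (target)
Conditions: 3 M aq HCl–MeOH (1:5), 45 °C, monitored and stopped at full conversion
Reagents that add atoms: none
Why: Acid-catalysed methanolysis of the three aryl methoxymethyl acetals, which leave as dimethoxymethane. Dilute methanolic acid at moderate temperature is the usual way to unmask prenylated flavanones and should be slow to open O1–C2 or to protonate the trisubstituted alkenes, so the 2S centre and the 2E chain should be kept.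

## Compound list

1 | phloroglucinol (benzene-1,3,5-triol) | Oc1cc(O)cc(O)c1 | starting material
2 | 5-{[tri(propan-2-yl)silyl]oxy}benzene-1,3-diol | CC(C)[Si](Oc1cc(O)cc(O)c1)(C(C)C)C(C)C | intermediate
3 | [3,5-bis(methoxymethoxy)phenoxy]tri(propan-2-yl)silane | COCOc1cc(OCOC)cc(O[Si](C(C)C)(C(C)C)C(C)C)c1 | intermediate
4 | geranyl bromide, (2E)-1-bromo-3,7-dimethylocta-2,6-diene | CC(C)=CCC/C(C)=C/CBr | starting material
5 | {2,6-bis(methoxymethoxy)-4-{[tri(propan-2-yl)silyl]oxy}phenyl}lithium | [Li]c1c(OCOC)cc(O[Si](C(C)C)(C(C)C)C(C)C)cc1OCOC | intermediate (not isolated)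
6 | {4-[(2E)-3,7-dimethylocta-2,6-dien-1-yl]-3,5-bis(methoxymethoxy)phenoxy}tri(propan-2-yl)silane | COCOc1cc(O[Si](C(C)C)(C(C)C)C(C)C)cc(OCOC)c1C/C=C(\C)CCC=C(C)C | intermediate
7 | 4-[(2E)-3,7-dimethylocta-2,6-dien-1-yl]-3,5-bis(methoxymethoxy)phenol | COCOc1cc(O)cc(OCOC)c1C/C=C(\C)CCC=C(C)C | intermediate
8 | 4-[(2E)-3,7-dimethylocta-2,6-dien-1-yl]-2-(hydroxymethyl)-3,5-bis(methoxymethoxy)phenol (present as its magnesium salt) | COCOc1cc(O)c(CO)c(OCOC)c1C/C=C(\C)CCC=C(C)C | intermediate (not isolated)
9 | 3-[(2E)-3,7-dimethylocta-2,6-dien-1-yl]-6-hydroxy-2,4-bis(methoxymethoxy)benzaldehyde | COCOc1cc(O)c(C=O)c(OCOC)c1C/C=C(\C)CCC=C(C)C | intermediate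
10 | rac-1-{3-[(2E)-3,7-dimethylocta-2,6-dien-1-yl]-6-hydroxy-2,4-bis(methoxymethoxy)phenyl}prop-2-yn-1-ol | COCOc1cc(O)c(C(O)C#C)c(OCOC)c1C/C=C(\C)CCC=C(C)C | intermediate
11 | 1-{3-[(2E)-3,7-dimethylocta-2,6-dien-1-yl]-6-hydroxy-2,4-bis(methoxymethoxy)phenyl}prop-2-yn-1-one | COCOc1cc(O)c(C(=O)C#C)c(OCOC)c1C/C=C(\C)CCC=C(C)C | intermediate (not isolated)
12 | (2E)-3-(diethylamino)-1-{3-[(2E)-3,7-dimethylocta-2,6-dien-1-yl]-6-hydroxy-2,4-bis(methoxymethoxy)phenyl}prop-2-en-1-one | COCOc1cc(O)c(C(=O)/C=C/N(CC)CC)c(OCOC)c1C/C=C(\C)CCC=C(C)C | intermediate (not isolated)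
13 | 6-[(2E)-3,7-dimethylocta-2,6-dien-1-yl]-5,7-bis(methoxymethoxy)-4H-chromen-4-one | COCOc1cc2occc(=O)c2c(OCOC)c1C/C=C(\C)CCC=C(C)C | intermediate
14 | 4-bromo-2,6-dimethoxyphenol | COc1cc(Br)cc(OC)c1O | starting material
15 | 5-bromo-1,3-dimethoxy-2-(methoxymethoxy)benzene | COCOc1c(OC)cc(Br)cc1OC | intermediate
16 | [3,5-dimethoxy-4-(methoxymethoxy)phenyl]lithium | [Li]c1cc(OC)c(OCOC)c(OC)c1 | intermediate (not isolated)
17 | lithium [3,5-dimethoxy-4-(methoxymethoxy)phenyl]tri(propan-2-yloxy)borate | [Li+].CC(C)O[B-](OC(C)C)(OC(C)C)c1cc(OC)c(OCOC)c(OC)c1 | intermediate (not isolated)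
18 | [3,5-dimethoxy-4-(methoxymethoxy)phenyl]boronic acid | COCOc1c(OC)cc(B(O)O)cc1OC | intermediate
19 | (2S)-2-[3,5-dimethoxy-4-(methoxymethoxy)phenyl]-6-[(2E)-3,7-dimethylocta-2,6-dien-1-yl]-5,7-bis(methoxymethoxy)-2,3-dihydro-4H-chromen-4-one | COc1cc([C@@H]2CC(=O)c3c(cc(OCOC)c(C/C=C(\C)CCC=C(C)C)c3OCOC)O2)cc(OC)c1OCOC | intermediate
20 | (2S)-5,7-dihydroxy-2-(4-hydroxy-3,5-dimethoxyphenyl)-6-[(2E)-3,7-dimethylocta-2,6-dien-1-yl]-2,3-dihydro-4H-chromen-4-one | COc1cc([C@@H]2CC(=O)c3c(cc(O)c(C/C=C(\C)CCC=C(C)C)c3O)O2)cc(OC)c1O | target

## Step count and least certain steps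

Total step count: 11. Longest linear sequence: 9 (steps 1 to 7, then 10 and 11); steps 8 and 9 form the two-step branch to 18.

**Step 10 (key step).** The chromone is an electron-rich vinylogous ester with a peri alkoxy group, so carbometalation may be slow and protodeboronation of the electron-rich boronic acid may outrun it. A second, 1,2-addition to the product ketone and incomplete or reversed facial selectivity are the other failure modes. Fallback from 9, returning at 19, with regiochemistry still fixed because only one phenol is free:
- Methylmagnesium bromide addition to 9 would give the carbinol rac-1-{3-[(2E)-3,7-dimethylocta-2,6-dien-1-yl]-6-hydroxy-2,4-bis(methoxymethoxy)phenyl}ethan-1-ol F1.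
- MnO2 oxidation would give the methyl ketone 1-{3-[(2E)-3,7-dimethylocta-2,6-dien-1-yl]-6-hydroxy-2,4-bis(methoxymethoxy)phenyl}ethan-1-one F2.
- Claisen–Schmidt condensation of F2 (KOH, EtOH) with 3,5-dimethoxy-4-(methoxymethoxy)benzaldehyde F3, made from syringaldehyde and MOMCl, would give the 2′-hydroxychalcone (2E)-1-{3-[(2E)-3,7-dimethylocta-2,6-dien-1-yl]-6-hydroxy-2,4-bis(methoxymethoxy)phenyl}-3-[3,5-dimethoxy-4-(methoxymethoxy)phenyl]prop-2-en-1-one F4.
- Enantioselective 6-endo oxa-Michael cyclisation of F4 with a bifunctional quinine- or quinidine-derived thiourea (pseudoenantiomer chosen for the 2S configuration) would lead to 19, with enrichment by crystallisation or chromatography on a chiral phase if the selectivity is incomplete.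

**Step 3.** Metalation may be incomplete, and the allylic substitution may leak into γ-attack or allyl scrambling, which would give the branched chain or erode the 2E geometry; homocoupling of the bromide is also possible. Fallback from 3, returning at 6, which reverses the roles of the partners:
- The aryllithium 5 is quenched with iodine to give the aryl iodide [4-iodo-3,5-bis(methoxymethoxy)phenoxy]tri(propan-2-yl)silane F5.
- F5 is coupled under α-selective Suzuki–Miyaura conditions (Pd(OAc)2 reduced in situ to zerovalent palladium, bulky biaryl phosphine, K3PO4, THF–H2O) with the geranyl pinacol boronate 2-[(2E)-3,7-dimethylocta-2,6-dien-1-yl]-4,4,5,5-tetramethyl-1,3,2-dioxaborolane F6, prepared from 4 by copper-catalysed borylation with B2pin2.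

**Step 7.** The electron-rich phenol may be oxidised on MnO2, the ortho-hydroxybenzylic carbinol may ionise and oligomerise before it is oxidised, and the ynone may close in the 5-exo mode. Fallback from 9, returning at 13, which avoids the ynone altogether:
- 9 is taken through carbinol F1 and methyl ketone F2 as described above.
- F2 is heated with Me2NCH(OMe)2 (toluene, 80 °C) to give the enaminone (2E)-3-(dimethylamino)-1-{3-[(2E)-3,7-dimethylocta-2,6-dien-1-yl]-6-hydroxy-2,4-bis(methoxymethoxy)phenyl}prop-2-en-1-one F7.
- F7 cyclises on silica gel or with acetic acid to 13.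

**Step 11.** Protonation of the trisubstituted alkenes may lead to cyclisation onto the freed C5 or C7 hydroxyl or to addition of HCl, and acid-catalysed opening of O1–C2 may erode the configuration at C2. Fallback from 19, returning at 20, which replaces protic solvolysis by an aprotic acetal-to-silyl-ether exchange:
- Me3SiOTf and 2,2′-bipyridyl (CH2Cl2, 0 °C) would convert the three aryl acetals into the tris(trimethylsilyl) ether (2S)-2-[3,5-dimethoxy-4-(trimethylsilyloxy)phenyl]-6-[(2E)-3,7-dimethylocta-2,6-dien-1-yl]-5,7-bis(trimethylsilyloxy)-2,3-dihydro-4H-chromen-4-one F8.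
- F8 is hydrolysed with water at neutral pH to 20.

## Further compounds

F1 | step 10 | rac-1-{3-[(2E)-3,7-dimethylocta-2,6-dien-1-yl]-6-hydroxy-2,4-bis(methoxymethoxy)phenyl}ethan-1-ol | COCOc1cc(O)c(C(C)O)c(OCOC)c1C/C=C(\C)CCC=C(C)C
F2 | step 10 | 1-{3-[(2E)-3,7-dimethylocta-2,6-dien-1-yl]-6-hydroxy-2,4-bis(methoxymethoxy)phenyl}ethan-1-one | COCOc1cc(O)c(C(C)=O)c(OCOC)c1C/C=C(\C)CCC=C(C)C
F3 | step 10 | 3,5-dimethoxy-4-(methoxymethoxy)benzaldehyde | COCOc1c(OC)cc(C=O)cc1OC
F4 | step 10 | (2E)-1-{3-[(2E)-3,7-dimethylocta-2,6-dien-1-yl]-6-hydroxy-2,4-bis(methoxymethoxy)phenyl}-3-[3,5-dimethoxy-4-(methoxymethoxy)phenyl]prop-2-en-1-one | COCOc1cc(O)c(C(=O)/C=C/c2cc(OC)c(OCOC)c(OC)c2)c(OCOC)c1C/C=C(\C)CCC=C(C)C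
F5 | step 3 | [4-iodo-3,5-bis(methoxymethoxy)phenoxy]tri(propan-2-yl)silane | COCOc1cc(O[Si](C(C)C)(C(C)C)C(C)C)cc(OCOC)c1I
F6 | step 3 | 2-[(2E)-3,7-dimethylocta-2,6-dien-1-yl]-4,4,5,5-tetramethyl-1,3,2-dioxaborolane | CC(C)=CCC/C(C)=C/CB1OC(C)(C)C(C)(C)O1
F7 | step 7 | (2E)-3-(dimethylamino)-1-{3-[(2E)-3,7-dimethylocta-2,6-dien-1-yl]-6-hydroxy-2,4-bis(methoxymethoxy)phenyl}prop-2-en-1-one | COCOc1cc(O)c(C(=O)/C=C/N(C)C)c(OCOC)c1C/C=C(\C)CCC=C(C)C
F8 | step 11 | (2S)-2-[3,5-dimethoxy-4-(trimethylsilyloxy)phenyl]-6-[(2E)-3,7-dimethylocta-2,6-dien-1-yl]-5,7-bis(trimethylsilyloxy)-2,3-dihydro-4H-chromen-4-one | COc1cc([C@@H]2CC(=O)c3c(cc(O[Si](C)(C)C)c(C/C=C(\C)CCC=C(C)C)c3O[Si](C)(C)C)O2)cc(OC)c1O[Si](C)(C)C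
A1 | alternative 1 | 1-{3-[(2E)-3,7-dimethylocta-2,6-dien-1-yl]-2,4,6-trihydroxyphenyl}ethan-1-one | CC(=O)c1c(O)cc(O)c(C/C=C(\C)CCC=C(C)C)c1O
A2 | alternative 1 | (2E)-1-{3-[(2E)-3,7-dimethylocta-2,6-dien-1-yl]-2,4,6-trihydroxyphenyl}-3-(4-hydroxy-3,5-dimethoxyphenyl)prop-2-en-1-one | COc1cc(/C=C/C(=O)c2c(O)cc(O)c(C/C=C(\C)CCC=C(C)C)c2O)cc(OC)c1O
A3 | alternative 2 | 2-{[(2E)-3,7-dimethylocta-2,6-dien-1-yl]oxy}-4,6-bis(methoxymethoxy)benzaldehyde | COCOc1cc(OCOC)c(C=O)c(OC/C=C(\C)CCC=C(C)C)c1
A4 | alternative 2 | 5-(3,7-dimethylocta-1,6-dien-3-yl)-2,4-bis(methoxymethoxy)-6-oxocyclohexa-1,3-diene-1-carbaldehyde (mixture of stereoisomers) | O=CC1=C(OCOC)C=C(OCOC)C(C(C)(C=C)CCC=C(C)C)C1=O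
A5 | alternative 2 | 3-[(2Z)-3,7-dimethylocta-2,6-dien-1-yl]-6-hydroxy-2,4-bis(methoxymethoxy)benzaldehyde | COCOc1cc(O)c(C=O)c(OCOC)c1C/C=C(/C)CCC=C(C)C
A6 | alternative 3 | (3S)-3-{4-[(2E)-3,7-dimethylocta-2,6-dien-1-yl]-3,5-bis(methoxymethoxy)phenoxy}-3-[3,5-dimethoxy-4-(methoxymethoxy)phenyl]propanoic acid | OC(=O)C[C@H](Oc1cc(OCOC)c(C/C=C(\C)CCC=C(C)C)c(OCOC)c1)c1cc(OC)c(OCOC)c(OC)c1
A7 | alternative 3 | methyl (3R)-3-hydroxy-3-[3,5-dimethoxy-4-(methoxymethoxy)phenyl]propanoate | COC(=O)C[C@@H](O)c1cc(OC)c(OCOC)c(OC)c1
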